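The small charge of X in violet stands beside little G, and little is easy to reckon as a correction to E. At the last violet reading, G and E together hold 99.7% of the Z charged.

| flask | Z | D | X | remark | time |
|---|---|---|---|---|---|
| violet | 1.7 M | 2.04 M | 0.42 M | run made earlier |  |
| teal | 1.7 M | 1 M | 0.85 M | run made earlier |  |
| flask | 1.7 M | 2.04 M | 0.850 M |  | 15 d |

| run | time / d | G / % | E / % |
|---|---|---|---|
| violet | 1.67 | 6.0 | 92.4 |
| violet | 3.00 | 5.9 | 94.5 |
| violet | 5.00 | 5.6 | 94.1 |
| violet | 6.00 | 6.2 | 93.0 |
| violet | 8.00 | 6.3 | 93.2 |
| violet | 10.0 | 6.3 | 93.4 |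
| teal | 0.625 | 19.6 | 50.7 |
| teal | 1.25 | 21.5 | 58.5 |
| teal | 2.50 | 24.8 | 58.3 |
| teal | 5.00 | 25.5 | 59.0 |
| teal | 10.0 | 25.9 | 59.3 |

(each reading ± 0.5 percentage points)

1. ratio of G to E at 25 min
2. ratio of G to E at 15 d
3. which of G and E there is more of at 15 d

- for E the J are counted in
- the numbers in the tables scatter by 0.5 percentage points (one standard deviation)
- steps under discussion: X + E <-> J; Z -> L; X + L -> G; X -> Q; D + L -> E

Violet reads 0.255 for the X share, the final c(G) over the charged c(X). Teal reads 0.518. In teal, E stops at 1.01 M against 1 M of D charged, so D is the limiting reagent there.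

Two chemists dispute the flask. The first, whose side I take, carries violet's share, since the flask has violet's c(D). That makes c(G) 0.217 M. The D charge covers the remaining Z, so that remainder counts as E, and the final ratio of G to E is 0.146. The second carries teal's share, since the flask has teal's c(X). That makes c(G) 0.440 M and the ratio 0.350.

The forecast's final ratio lies nearer the first side's than the second's, and it is lower than mine: 0.13 at 15 d, between 0.105 and 0.165, with 0.3 at 25 min and E ahead. Its words: “The final ratio is robust”.

The flask gives 1.13 at 25 min, above the forecast's high end. It gives 0.157 at 15 d, inside the forecast's range, and E leads.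

    X + E ⇌ J, settled at all times (K = 31.0 L mol⁻¹)
    Z → L (k = 0.114 h⁻¹)
    X + L → G (k = 2.88 L mol⁻¹ h⁻¹)
    X → Q (k = 0.230 h⁻¹)
    D + L → E (k = 0.983 L mol⁻¹ h⁻¹)

The flask's X share is 0.271, against violet's reading of 0.255, and it is lower than teal's reading of 0.518. The second view has its region in the neighbour, this flask with 0.51 M of D, less than teal's charge. I give it teal's share, so c(G) is 0.440 M. E is capped at the D charged, so the ratio is 0.863. The neighbour itself gives G 27.0% and E 30.0%, with 0% of its D left, and a ratio of 0.900.

The numbers in the tables are calculated with made-up constants, noise included.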